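The phthalide is disconnected across its lactone ring. C1 and C3 are attached to the adjacent ring carbons C7a and C3a, and C3a sits next to oxygenated C4, so the benzene ring maps onto a 3-alkoxybenzyne (C3a≡C7a). One operation, the coupling of this aryne with tert-butyl isocyanide and formaldehyde, forms C7a–C1, C3a–C3 and O2–C1 and closes the five-membered ring as an N-tert-butyl imidate, a masked lactone. The aryne comes from an ortho-silylaryl triflate carrying OMe and two MOM ethers, made from 2,3-dihydroxy-4-methoxybenzaldehyde. Acid then unveils the dihydroxyphthalide, whose more acidic C5 hydroxyl is alkylated with a farnesol-derived allylic bromide bearing the tertiary acetate.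

Key step: step 5

Remark: formaldehyde 10 is charged as dry paraformaldehyde, which releases the monomer in the flask; bromohydrin 16 is a racemate whose only stereocentre is removed in step 9, and the target has no stereocentre, only two E alkenes carried through from farnesol.

Step 1
Reactants: 1 2,3-dihydroxy-4-methoxybenzaldehyde
Product: 2 4-methoxy-2,3-bis(methoxymethoxy)benzaldehyde
Conditions: NaH (2.4 equiv), MOMCl (2.4 equiv), DMF, 0 °C to rt
Reagents that add atoms: chloromethyl methyl ether (MOMCl), COCCl
Why: Double Williamson-type O-alkylation of the catechol dianion, in which NaH also frees the hydrogen-bonded ortho hydroxyl, gives acetal ethers that later tolerate peracid, organolithium and fluoride.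

Step 2
Reactants: 2 4-methoxy-2,3-bis(methoxymethoxy)benzaldehyde
Product: 4 4-methoxy-2,3-bis(methoxymethoxy)phenol, via aryl formate 3 (not isolated)
Conditions: mCPBA, CH2Cl2, 0 °C to rt; aqueous NaHCO3/Na2S2O3 wash; then K2CO3 (cat.), MeOH, rt
Reagents that add atoms: meta-chloroperoxybenzoic acid (mCPBA), O=C(OO)c1cccc(Cl)c1
Why: Dakin-type sequence in which Baeyer–Villiger oxidation proceeds with migration of the electron-rich aryl group (ortho and para alkoxy donors) rather than hydride, and the aryl formate is then transesterified with methanol only after the peracid has been destroyed, so the oxidation-prone phenol never meets oxidant.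

Step 3
Reactants: 4 4-methoxy-2,3-bis(methoxymethoxy)phenol
Product: 5 6-bromo-4-methoxy-2,3-bis(methoxymethoxy)phenol
Conditions: NBS (1.0 equiv), i-Pr2NH (cat.), CH2Cl2, −20 to 0 °C
Reagents that add atoms: N-bromosuccinimide, O=C1CCC(=O)N1Br
Why: Amine-mediated ortho-selective electrophilic bromination of a phenol, in which the free hydroxyl (the strongest donor, with its para position blocked by OMe) should steer bromine to C6, its only free ortho position, while the acid-free medium spares the MOM ethers.

Step 4
Reactants: 5 6-bromo-4-methoxy-2,3-bis(methoxymethoxy)phenol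
Product: 8 4-methoxy-2,3-bis(methoxymethoxy)-6-(trimethylsilyl)phenyl trifluoromethanesulfonate, via aryl trimethylsilyl ether 6 (not isolated), via lithium silylphenoxide 7 (not isolated)
Conditions: (Me3Si)2NH, THF, 65 °C, then evaporate; n-BuLi, THF, −78 °C; Tf2O, −78 °C
Reagents that add atoms: hexamethyldisilazane, C[Si](C)(C)N[Si](C)(C)C; trifluoromethanesulfonic anhydride, O=S(=O)(OS(=O)(=O)C(F)(F)F)C(F)(F)F
Why: Silylation of the phenol, bromine–lithium exchange and 1,3-shift of silicon from oxygen to the ortho carbanion (retro-Brook rearrangement) give phenoxide 7, which is O-triflated, the standard one-pot route from 2-bromophenols to ortho-silylaryl triflates; exchange at −78 °C outruns any directed deprotonation because neither MOM group has a free ortho position.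

Step 5
Reactants: 8 4-methoxy-2,3-bis(methoxymethoxy)-6-(trimethylsilyl)phenyl trifluoromethanesulfonate; 9 tert-butyl isocyanide; 10 formaldehyde (as paraformaldehyde)
Product: 12 (Z)-N-tert-butyl-6-methoxy-4,5-bis(methoxymethoxy)isobenzofuran-1(3H)-imine, via aryne 11 (not isolated)
Conditions: 9 (2 equiv), (CH2O)n (5 equiv CH2O), CsF (3 equiv), 18-crown-6, THF, 60 °C, sealed tube
Reagents that add atoms: tert-butyl isocyanide (9), CC(C)(C)[N+]#[C-]; formaldehyde (10), C=O
Why: Fluoride attacks silicon and the incipient aryl anion at C7a expels the neighbouring triflate, releasing aryne 11; the isocyanide carbon of 9 then adds to C7a, the aryl anion thus placed at C3a adds to formaldehyde, and the resulting alkoxide attacks the nitrilium carbon. The closest known reaction type is the three-component coupling of arynes, isocyanides and aldehydes to N-substituted 1-imino-1,3-dihydroisobenzofurans, applied here with formaldehyde (unzipped from paraformaldehyde by fluoride and heat) as the carbonyl partner. The single new ring, the five-membered oxygen heterocycle, closes by 5-exo-dig attack of oxygen on the nitrilium carbon. No stereocentre is created, and the C=N geometry (expected Z, tert-butyl turned away from the peri C7–H) is lost on hydrolysis. The step needs regioselective addition of the isocyanide to C7a, which the OMOM group on C4 secures: flanking C3a, it distorts the aryne and inductively stabilises negative charge at C3a, so the nucleophile enters at the remote terminus as with other 3-alkoxybenzynes. Excess 9 and formaldehyde and the slow release of the aryne by sparingly soluble CsF are meant to suppress aryne–isocyanide oligomers and premature protonation of the aryl anion.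

Step 6
Reactants: 12 (Z)-N-tert-butyl-6-methoxy-4,5-bis(methoxymethoxy)isobenzofuran-1(3H)-imine
Product: 13 4,5-dihydroxy-6-methoxyisobenzofuran-1(3H)-one
Conditions: 3 M aqueous HCl, MeOH, 50 °C
Reagents that add atoms: water, O
Why: Acid hydrolysis of the cyclic imidate (N-protonation, addition of water, loss of tert-butylamine as its ammonium salt) gives the lactone while the same acid cleaves both MOM acetals by exchange with methanol, and any ring-opened hydroxy amide would relactonise under these conditions.

Step 7
Reactants: 14 (2E,6E)-farnesol
Product: 15 (2E,6E)-3,7,11-trimethyldodeca-2,6,10-trien-1-yl acetate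
Conditions: Ac2O, pyridine, DMAP (cat.), CH2Cl2, rt
Reagents that add atoms: acetic anhydride, CC(=O)OC(C)=O
Why: Routine acylation of a primary alcohol, which protects the hydroxyl and inductively deactivates the neighbouring C2=C3 alkene towards the electrophile of the next step.

Step 8
Reactants: 15 (2E,6E)-3,7,11-trimethyldodeca-2,6,10-trien-1-yl acetate
Product: 16 (2E,6E)-10-bromo-11-hydroxy-3,7,11-trimethyldodeca-2,6-dien-1-yl acetate (racemic)
Conditions: NBS (1.1 equiv), THF/H2O, 0 °C
Reagents that add atoms: N-bromosuccinimide, O=C1CCC(=O)N1Br; water, O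
Why: Bromohydrin formation with the established preference of farnesyl esters for attack at the terminal trisubstituted alkene in aqueous medium, water opening the bromonium ion at the more substituted carbon (Markovnikov) to place the tertiary hydroxyl on C11 and bromine on C10, without facial control and without need of it.

Step 9
Reactants: 16 (2E,6E)-10-bromo-11-hydroxy-3,7,11-trimethyldodeca-2,6-dien-1-yl acetate
Product: 17 (2E,6E)-11-hydroxy-3,7,11-trimethyldodeca-2,6-dien-1-yl acetate
Conditions: Bu3SnH, AIBN (cat.), toluene, 80 °C
Reagents that add atoms: none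
Why: Radical-chain tin hydride dehalogenation of the secondary C–Br bond, in which the C10 radical has no favourable cyclisation onto the C6=C7 alkene (only 4-exo or 5-endo modes), so hydrogen-atom transfer should prevail and esters and alkenes stay untouched.

Step 10
Reactants: 17 (2E,6E)-11-hydroxy-3,7,11-trimethyldodeca-2,6-dien-1-yl acetate
Product: 18 (2E,6E)-3,7,11-trimethyldodeca-2,6-diene-1,11-diyl diacetate
Conditions: Ac2O, Et3N, DMAP (0.2 equiv), CH2Cl2, 40 °C
Reagents that add atoms: acetic anhydride, CC(=O)OC(C)=O
Why: DMAP-catalysed acylation through the N-acetylpyridinium ion, which is reactive enough to esterify a tertiary alcohol under basic conditions that cannot ionise it.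

Step 11
Reactants: 18 (2E,6E)-3,7,11-trimethyldodeca-2,6-diene-1,11-diyl diacetate
Product: 19 (6E,10E)-12-hydroxy-2,6,10-trimethyldodeca-6,10-dien-2-yl acetate
Conditions: K2CO3 (cat.), MeOH, 0 °C
Reagents that add atoms: none
Why: Chemoselective transesterification, the unhindered primary allylic acetate being methanolysed much faster than the tertiary acetate, whose carbonyl is shielded by the fully substituted carbinol carbon.

Step 12
Reactants: 19 (6E,10E)-12-hydroxy-2,6,10-trimethyldodeca-6,10-dien-2-yl acetate
Product: 20 (6E,10E)-12-bromo-2,6,10-trimethyldodeca-6,10-dien-2-yl acetate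
Conditions: CBr4, PPh3, CH2Cl2, 0 °C; used at once
Reagents that add atoms: carbon tetrabromide, BrC(Br)(Br)Br
Why: Appel reaction, in which bromide displaces the alkoxyphosphonium group in an SN2 manner under neutral conditions, preserving the E geometry of the allylic alkene and the acid-sensitive tertiary acetate.

Step 13
Reactants: 13 4,5-dihydroxy-6-methoxyisobenzofuran-1(3H)-one; 20 (6E,10E)-12-bromo-2,6,10-trimethyldodeca-6,10-dien-2-yl acetate
Product: 21 (6E,10E)-12-[(4-hydroxy-6-methoxy-1-oxo-1,3-dihydroisobenzofuran-5-yl)oxy]-2,6,10-trimethyldodeca-6,10-dien-2-yl acetate (farnesylemefuranone F)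
Conditions: 20 (1.05 equiv), KHCO3 (1.2 equiv), DMF, 40 °C, under N2
Reagents that add atoms: none
Why: Williamson ether synthesis under weak-base control, in which KHCO3 ionises only the more acidic C5 hydroxyl (para to the lactone carbonyl and flanked by two oxygen substituents, the selectivity pattern of gallate and protocatechuate esters) and SN2 attack on the primary allylic bromide keeps both E alkenes, while the C4 hydroxyl, meta to the carbonyl, stays largely un-ionised and so limits double alkylation.

Compound list
1 | 2,3-dihydroxy-4-methoxybenzaldehyde | COc1ccc(C=O)c(O)c1O | starting material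
2 | 4-methoxy-2,3-bis(methoxymethoxy)benzaldehyde | COc1ccc(C=O)c(OCOC)c1OCOC | intermediate
3 | 4-methoxy-2,3-bis(methoxymethoxy)phenyl formate | COc1ccc(OC=O)c(OCOC)c1OCOC | intermediate
4 | 4-methoxy-2,3-bis(methoxymethoxy)phenol | COc1ccc(O)c(OCOC)c1OCOC | intermediate
5 | 6-bromo-4-methoxy-2,3-bis(methoxymethoxy)phenol | COc1cc(Br)c(O)c(OCOC)c1OCOC | intermediate
6 | [6-bromo-4-methoxy-2,3-bis(methoxymethoxy)phenoxy]trimethylsilane | COc1cc(Br)c(O[Si](C)(C)C)c(OCOC)c1OCOC | intermediate
7 | lithium 4-methoxy-2,3-bis(methoxymethoxy)-6-(trimethylsilyl)phenoxide | COc1cc([Si](C)(C)C)c([O-])c(OCOC)c1OCOC.[Li+] | intermediate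
8 | 4-methoxy-2,3-bis(methoxymethoxy)-6-(trimethylsilyl)phenyl trifluoromethanesulfonate | COc1cc([Si](C)(C)C)c(OS(=O)(=O)C(F)(F)F)c(OCOC)c1OCOC | intermediate
9 | tert-butyl isocyanide | CC(C)(C)[N+]#[C-] | starting material
10 | formaldehyde (charged as paraformaldehyde) | C=O | starting material
11 | 5-methoxy-3,4-bis(methoxymethoxy)benzyne (1,2-didehydrobenzene) | COC1=CC#CC(OCOC)=C1OCOC | intermediate
12 | (Z)-N-tert-butyl-6-methoxy-4,5-bis(methoxymethoxy)isobenzofuran-1(3H)-imine | COc1cc2c(c(OCOC)c1OCOC)CO/C2=N\C(C)(C)C | intermediate
13 | 4,5-dihydroxy-6-methoxyisobenzofuran-1(3H)-one | COc1cc2c(c(O)c1O)COC2=O | intermediate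
14 | (2E,6E)-farnesol | CC(C)=CCC/C(C)=C/CC/C(C)=C/CO | starting material
15 | (2E,6E)-3,7,11-trimethyldodeca-2,6,10-trien-1-yl acetate | CC(C)=CCC/C(C)=C/CC/C(C)=C/COC(C)=O | intermediate
16 | (2E,6E)-10-bromo-11-hydroxy-3,7,11-trimethyldodeca-2,6-dien-1-yl acetate (racemic) | CC(C)(O)C(Br)CC/C(C)=C/CC/C(C)=C/COC(C)=O | intermediate
17 | (2E,6E)-11-hydroxy-3,7,11-trimethyldodeca-2,6-dien-1-yl acetate | CC(C)(O)CCC/C(C)=C/CC/C(C)=C/COC(C)=O | intermediate
18 | (2E,6E)-3,7,11-trimethyldodeca-2,6-diene-1,11-diyl diacetate | CC(=O)OC(C)(C)CCC/C(C)=C/CC/C(C)=C/COC(C)=O | intermediate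
19 | (6E,10E)-12-hydroxy-2,6,10-trimethyldodeca-6,10-dien-2-yl acetate | CC(=O)OC(C)(C)CCC/C(C)=C/CC/C(C)=C/CO | intermediate
20 | (6E,10E)-12-bromo-2,6,10-trimethyldodeca-6,10-dien-2-yl acetate | CC(=O)OC(C)(C)CCC/C(C)=C/CC/C(C)=C/CBr | intermediate
21 | (6E,10E)-12-[(4-hydroxy-6-methoxy-1-oxo-1,3-dihydroisobenzofuran-5-yl)oxy]-2,6,10-trimethyldodeca-6,10-dien-2-yl acetate (farnesylemefuranone F) | COc1cc2c(c(O)c1OC/C=C(\C)CC/C=C(\C)CCCC(C)(C)OC(C)=O)COC2=O | target

Total step count: 13.
Longest linear sequence: 7 steps (steps 1–6 then 13; the side-chain branch, steps 7–12 then 13, is equally long).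

Steps most likely to fail

1. Step 5. Monomeric formaldehyde may be released too slowly from the polymer, so that the aryl anion is protonated or the aryne is consumed by further isocyanide or aryne instead of being intercepted; some leakage in the site of isocyanide addition is a lesser concern. The fallback sets out from aldehyde 2 and comes back to the route at 13, without an aryne. The formyl group of 2 is masked in the flask with LiN(Me)CH2CH2NMe2 (THF, −20 °C) as its α-amino alkoxide, which directs ortho-lithiation by n-BuLi to the only position next to it (the future C7a). Quenching with CO2 and mild acidic work-up should give 2-formyl-5-methoxy-3,4-bis(methoxymethoxy)benzoic acid F1. NaBH4 reduction of the aldehyde and acidification should lactonise to 6-methoxy-4,5-bis(methoxymethoxy)isobenzofuran-1(3H)-one F2, and the acid treatment of step 6 then gives 13. The formyl carbon of 2 becomes C3 and CO2 supplies C1, so the same substitution pattern results.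

2. Step 13. Site control in the O-alkylation may be lost through ionisation and alkylation of the C4 hydroxyl or a second alkylation, and the catechol may be air-oxidised under base. The fallback sets out from 13 and alcohol 19 and comes back at 21. It is a Mitsunobu etherification (PPh3, diisopropyl azodicarboxylate, THF, 0 °C), in which only the more acidic C5 hydroxyl is acidic enough to protonate the betaine and the primary allylic oxyphosphonium ion is displaced in an SN2 manner. No base and no free phenoxide are present, the bromide is not needed, and no new compound is made (F0).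

3. Step 3. The bromination may lose site control (attack at C5 next to OMe, or double bromination), or NBS may oxidise the electron-rich phenol towards a quinone. The fallback sets out from phenol 4 and comes back at 7, hence 8, replacing electrophilic substitution by directed ortho-metalation. O-carbamoylation (ClCONEt2, NaH, THF) should give 4-methoxy-2,3-bis(methoxymethoxy)phenyl N,N-diethylcarbamate F3. Lithiation with s-BuLi/TMEDA at −78 °C can occur only at C6, the one free position ortho to the carbamate, and quenching with Me3SiCl at that temperature (before anionic Fries rearrangement sets in) should give 4-methoxy-2,3-bis(methoxymethoxy)-6-(trimethylsilyl)phenyl N,N-diethylcarbamate F4. LiAlH4 in THF removes the carbamate to give 4-methoxy-2,3-bis(methoxymethoxy)-6-(trimethylsilyl)phenol F5. Deprotonation with n-BuLi gives 7, which is triflated with Tf2O as in step 4.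

Further compounds
F1 | step 5 | 2-formyl-5-methoxy-3,4-bis(methoxymethoxy)benzoic acid | COc1cc(C(=O)O)c(C=O)c(OCOC)c1OCOC
F2 | step 5 | 6-methoxy-4,5-bis(methoxymethoxy)isobenzofuran-1(3H)-one | COc1cc2c(c(OCOC)c1OCOC)COC2=O
F0 | step 13 | none | none
F3 | step 3 | 4-methoxy-2,3-bis(methoxymethoxy)phenyl N,N-diethylcarbamate | CCN(CC)C(=O)Oc1ccc(OC)c(OCOC)c1OCOC
F4 | step 3 | 4-methoxy-2,3-bis(methoxymethoxy)-6-(trimethylsilyl)phenyl N,N-diethylcarbamate | CCN(CC)C(=O)Oc1c([Si](C)(C)C)cc(OC)c(OCOC)c1OCOC
F5 | step 3 | 4-methoxy-2,3-bis(methoxymethoxy)-6-(trimethylsilyl)phenol | COc1cc([Si](C)(C)C)c(O)c(OCOC)c1OCOC
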